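**The question.** Find when J stands highest in this flask within 40 min, how high it stands, and how long it stays above the share of that peak asked for below.

in all of them: Q 10 mM (fed, over 12 min)

|  | G | remark | time |
|---|---|---|---|
| Thursday's | 0.034 mol% | run made earlier; the fed solution adds 0.50 times the starting volume |  |
| Sunday's | 0.075 mol% | run made earlier; the fed solution adds 0.50 times the starting volume |  |
| flask | 0.05 mol% | the fed solution adds 0.50 times the starting volume | 40 min |

| run | time / min | J / % |
|---|---|---|
| Thursday's | 4.00 | 17.0 |
| Thursday's | 8.00 | 33.8 |
| Thursday's | 12.0 | 50.9 |
| Thursday's | 25.0 | 58.9 |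
| Sunday's | 4.00 | 18.0 |
| Sunday's | 8.00 | 34.2 |
| Sunday's | 12.0 | 53.3 |
| Sunday's | 25.0 | 44.0 |

(readings scatter by 1 percentage point)

- the best time, 40 min at the latest, for J
- the amount of J, in percent of the Q charged, at that time
- earliest time at which at least nineteen twentieths of that best amount are there, in min
- latest time at which they still are, in min

**Bench rule.** Start from the usual rule of thumb: treat each step as pseudo-first-order with its rate proportional to G, so that more G shortens every time in proportion. Test it at the end of the feed, where Sunday's loading is 2.21 times Thursday's, yet J reads 53.3% against 50.9%, a ratio of 1.05. So keep the rule out of the feed and start its clock at 12 min, after which the two runs part: by 25.0 min Thursday's run has climbed to 58.9% and Sunday's has fallen to 44.0%.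

**Equal work.** Reckon 19.5 min from Sunday's span after the feed, multiplied by Sunday's G per starting volume and divided by this flask's, and call it the equal-work wait, the time after the feed in which this flask's G does what Sunday's did. Thursday's span shrinks the same way to 8.84 min. Thursday's last reading is the highest of both runs, so commit to a best near 58.9%, reached by about 20.8 min.

**The forecast.** The forecast, holding of a slow pool and of the loss of J that after the feed “both run at rates proportional to G”, gives 61% at 18 min, earlier than this reckoning, with the window from 14.3 min to 22.5 min.

**The result.** Q + G → J + G, rate k1*[Q]*[G]/(1 + ([Q]/Km1) + ([Q]/Ksi1)^2) (20.0 mM, 6.90 mM, k = 3.80 × 10⁵ L mol⁻¹ min⁻¹); J + G ⇌ Z + G, rate k2*[G]*[J] forward; the back reaction follows from the equilibrium constant (K = 1.70, k = 76000 L mol⁻¹ min⁻¹); G ⇌ E (K = 3.60, k = 0.190 min⁻¹)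

The flask peaks at 15.6 min with 57.8% and stays above the asked share of that from 12.9 min to 19.9 min, so the peak comes earlier than reckoned. At the peak, Q still stands at 7.74% and Z at 34.5%. The equal-work wait puts Sunday's stage at 31.5 min, and the flask holds 44.5% at 31.3 min, against Sunday's reading of 44.0%.

**Second flask.** With Q at 17 mM and the same loading, G per volume grows with the charge, so the wait shrinks to 11.5 min, shorter than Sunday's span. Expect this neighbour's J to top out near Sunday's highest reading, 53.3%. The computed neighbour reaches 52.6%.

(The readings stem from a simulated flask with constants of no real substance, noise included.)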